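## Retrosynthetic overview

1. The C4–O–C4 ether is made last: the (2S)-flavan-4-yl cation of the 5-hydroxy-6,7-dimethoxy half (as its 4,5-diacetate) is captured by the O-silylated (2S,4R)-5,6,7-trimethoxyflavan-4-ol. This capture sets the last stereocentre (2,4-trans).
2. Each half comes from a racemic flavanone by Noyori transfer-hydrogenative kinetic resolution, which selects C2 = S and gives the cis-4-ol. The nucleophilic half is then inverted at C4 (Mitsunobu); the electrophilic half needs no defined C4.
3. Both flavanones derive from one racemic 5,6,7-trimethoxyflavanone; the 5-OH of one half is exposed by chelation-controlled BCl3 demethylation.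
4. The only ring-forming step is the intramolecular oxa-Michael cyclisation of a 2'-hydroxychalcone, made by Claisen–Schmidt condensation of the acetophenone with benzaldehyde.
5. Ring order: the pyranone ring is closed once, before the route divides; the two chromane units are then joined through oxygen and no further ring is formed.

Assumption: compound 1 is bought (catalogue compound, also sold as 6'-hydroxy-2',3',4'-trimethoxyacetophenone); both reductions are kinetic resolutions, so each uses at most half of its racemic ketone.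

## Route

Step 1
Reactants: 1 2'-hydroxy-4',5',6'-trimethoxyacetophenone; 2 benzaldehyde
Product: 3 (E)-2'-hydroxy-4',5',6'-trimethoxychalcone
Conditions: KOH (50% aq, 5 equiv), EtOH, rt, 36 h; then 2 M HCl
Reagents that add atoms: none
Why: Claisen–Schmidt (crossed aldol) condensation of the ketone enolate with the non-enolisable aldehyde, with E1cB dehydration giving the conjugated E-enone, while the phenoxide present in strong base keeps the chalcone open.

Step 2
Reactants: 3 (E)-2'-hydroxy-4',5',6'-trimethoxychalcone
Product: 4 rac-5,6,7-trimethoxyflavanone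
Conditions: NaOAc (3 equiv), EtOH–H2O 9:1, reflux, 24 h (unchanged 3 recycled)
Reagents that add atoms: none
Why: Intramolecular oxa-Michael addition (6-endo-trig) of the 2'-phenol to the enone closes the pyranone ring, the 6'-OMe twisting the chalcone out of conjugation so that the equilibrium favours the flavanone; C2 is formed racemic here and is resolved in steps 3 and 9.

Step 3
Reactants: 4 rac-5,6,7-trimethoxyflavanone
Product: 5 (2S,4S)-5,6,7-trimethoxyflavan-4-ol
Conditions: RuCl[(S,S)-TsDPEN](p-cymene) (1 mol%), HCO2H/Et3N 5:2, EtOAc, 30 °C, to ca. 45–48% conversion; chromatography removes unreacted (R)-4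
Reagents that add atoms: none
Why: Noyori asymmetric transfer hydrogenation run as a kinetic resolution: the (S,S)-catalyst gives the (4S)-benzylic alcohol (as with 4-chromanone), and only (S)-4 can take that hydride along the favoured axial path that leads to the 2,4-cis alcohol, so C2 = S is selected and C4 = S is set.

Step 4
Reactants: 5 (2S,4S)-5,6,7-trimethoxyflavan-4-ol
Product: 6 (2S,4R)-5,6,7-trimethoxyflavan-4-yl 4-nitrobenzoate
Conditions: 4-nitrobenzoic acid, PPh3, DIAD, THF, 0 °C → rt; Et3N-deactivated silica
Reagents that add atoms: 4-nitrobenzoic acid, O=C(O)c1ccc(cc1)[N+](=O)[O-]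
Why: Mitsunobu reaction, in which SN2 attack of the carboxylate on the alkoxyphosphonium inverts C4 (4S → 4R); if this electron-rich benzylic centre ionises instead, axial recombination gives the same 2,4-trans ester.

Step 5
Reactants: 6 (2S,4R)-5,6,7-trimethoxyflavan-4-yl 4-nitrobenzoate
Product: 7 (2S,4R)-5,6,7-trimethoxyflavan-4-ol
Conditions: LiOH·H2O (2 equiv), THF–H2O 3:1, 0 °C → rt; 7 extracted, aqueous phase then acidified (HCl)
Reagents that add atoms: none
Why: Saponification by acyl–oxygen cleavage leaves the C4–O bond and the 4R centre untouched; methanol is avoided because this ester can solvolyse (SN1) to a methyl ether, whereas in aqueous THF any such leakage still ends in the alcohol.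

Step 6
Reactants: 7 (2S,4R)-5,6,7-trimethoxyflavan-4-ol
Product: 8 (2S,4R)-5,6,7-trimethoxy-4-(trimethylsilyloxy)flavan
Conditions: N-(trimethylsilyl)imidazole (1.5 equiv), CH2Cl2, rt; filtration through basic alumina
Reagents that add atoms: N-(trimethylsilyl)imidazole, C[Si](C)(C)n1ccnc1
Why: Neutral O-silylation of the acid-sensitive benzylic alcohol touches no stereocentre and provides an aprotic O-nucleophile for the Lewis-acid coupling.

Step 7
Reactants: 4 rac-5,6,7-trimethoxyflavanone
Product: 9 rac-5-hydroxy-6,7-dimethoxyflavanone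
Conditions: BCl3 (1.2 equiv, 1 M in CH2Cl2), CH2Cl2, −78 → 0 °C; H2O
Reagents that add atoms: none
Why: Chelation-controlled Lewis-acid ether cleavage, in which boron bridges C4=O and the peri 5-OMe so that chloride removes only that methyl group; it is done on racemic material, so any ring opening is harmless.

Step 8
Reactants: 9 rac-5-hydroxy-6,7-dimethoxyflavanone
Product: 10 rac-5-acetoxy-6,7-dimethoxyflavanone
Conditions: Ac2O (2 equiv), pyridine, DMAP (5 mol%), rt
Reagents that add atoms: acetic anhydride, CC(=O)OC(C)=O
Why: DMAP-catalysed acetylation of the chelated phenol frees the ketone from its hydrogen bond (needed for clean reduction) and protects the phenol for the cationic coupling.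

Step 9
Reactants: 10 rac-5-acetoxy-6,7-dimethoxyflavanone
Product: 11 (2S,4S)-5-acetoxy-6,7-dimethoxyflavan-4-ol
Conditions: RuCl[(S,S)-TsDPEN](p-cymene) (1 mol%), HCO2H/Et3N 5:2, EtOAc, 30 °C, to ca. 45–48% conversion; chromatography removes unreacted (R)-10
Reagents that add atoms: none
Why: The same Noyori transfer-hydrogenative kinetic resolution as in step 3, the (S,S)-catalyst reducing only the (S)-ketone to the cis-(2S,4S)-alcohol, which fixes C2 = S for this half.

Step 10
Reactants: 11 (2S,4S)-5-acetoxy-6,7-dimethoxyflavan-4-ol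
Product: 12 (2S,4S)-4,5-diacetoxy-6,7-dimethoxyflavan
Conditions: Ac2O (1.5 equiv), pyridine, DMAP (5 mol%), CH2Cl2, 0 °C; Et3N-deactivated silica
Reagents that add atoms: acetic anhydride, CC(=O)OC(C)=O
Why: O-acetylation turns the benzylic hydroxyl into the leaving group for the coupling (its C4 configuration is lost on ionisation), and any 4-O-acetyl/5-OH isomer formed by acyl migration in step 9 converges on the same diacetate.

Step 11
Reactants: 12 (2S,4S)-4,5-diacetoxy-6,7-dimethoxyflavan; 8 (2S,4R)-5,6,7-trimethoxy-4-(trimethylsilyloxy)flavan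
Product: 14 beilschmieflavonoid B, via 5-O-acetylbeilschmieflavonoid B 13 (not isolated)
Conditions: 12 (1 equiv), 8 (1.3 equiv), TMSOTf (10 mol%), 2,6-di-tert-butyl-4-methylpyridine (20 mol%), 4 Å MS, CH2Cl2, −78 °C, 1 h; Et3N; concentrate; then K2CO3 (cat.), MeOH–THF, 0 °C → rt; NH4Cl work-up, neutralised silica
Reagents that add atoms: none
Why: TMSOTf-catalysed SN1 etherification (acetate/silyl ether exchange): the (2S)-flavan-4-yl cation from 12 is attacked by the oxygen of 8 pseudo-axially, trans to the equatorial 2-phenyl and away from the peri 5-acetoxy group, which sets the new C4 as R, while C4 of 8 keeps its C–O bond and configuration; base-catalysed transesterification then frees the 5-OH.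

Note: unreacted (R)-4 and (R)-10 from steps 3 and 9 can be racemised through the chalcone (NaOAc, EtOH, reflux) and resubmitted.

## Compound list

1 | 2'-hydroxy-4',5',6'-trimethoxyacetophenone | COc1cc(O)c(C(C)=O)c(OC)c1OC | starting material
2 | benzaldehyde | O=Cc1ccccc1 | starting material
3 | (E)-2'-hydroxy-4',5',6'-trimethoxychalcone | COc1cc(O)c(C(=O)/C=C/c2ccccc2)c(OC)c1OC | intermediate
4 | rac-5,6,7-trimethoxyflavanone (racemic 5,6,7-trimethoxy-2-phenylchroman-4-one) | O=C1CC(c2ccccc2)Oc2cc(OC)c(OC)c(OC)c21 | intermediate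
5 | (2S,4S)-5,6,7-trimethoxyflavan-4-ol (2,4-cis) | O[C@H]1C[C@@H](c2ccccc2)Oc2cc(OC)c(OC)c(OC)c21 | intermediate
6 | (2S,4R)-5,6,7-trimethoxyflavan-4-yl 4-nitrobenzoate (2,4-trans) | O=C(O[C@@H]1C[C@@H](c2ccccc2)Oc2cc(OC)c(OC)c(OC)c21)c1ccc(cc1)[N+](=O)[O-] | intermediate
7 | (2S,4R)-5,6,7-trimethoxyflavan-4-ol (2,4-trans) | O[C@@H]1C[C@@H](c2ccccc2)Oc2cc(OC)c(OC)c(OC)c21 | intermediate
8 | (2S,4R)-5,6,7-trimethoxy-4-(trimethylsilyloxy)flavan | C[Si](C)(C)O[C@@H]1C[C@@H](c2ccccc2)Oc2cc(OC)c(OC)c(OC)c21 | intermediate
9 | rac-5-hydroxy-6,7-dimethoxyflavanone | O=C1CC(c2ccccc2)Oc2cc(OC)c(OC)c(O)c21 | intermediate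
10 | rac-5-acetoxy-6,7-dimethoxyflavanone | O=C1CC(c2ccccc2)Oc2cc(OC)c(OC)c(OC(C)=O)c21 | intermediate
11 | (2S,4S)-5-acetoxy-6,7-dimethoxyflavan-4-ol (2,4-cis) | O[C@H]1C[C@@H](c2ccccc2)Oc2cc(OC)c(OC)c(OC(C)=O)c21 | intermediate
12 | (2S,4S)-4,5-diacetoxy-6,7-dimethoxyflavan | CC(=O)O[C@H]1C[C@@H](c2ccccc2)Oc2cc(OC)c(OC)c(OC(C)=O)c21 | intermediate
13 | 5-O-acetylbeilschmieflavonoid B (the target with its phenol acetylated; both units 2S,4R) | COc1cc2c(c(OC(C)=O)c1OC)[C@H](O[C@@H]1C[C@@H](c3ccccc3)Oc3cc(OC)c(OC)c(OC)c31)C[C@@H](c1ccccc1)O2 | intermediate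
14 | beilschmieflavonoid B | COc1cc2c(c(O)c1OC)[C@H](O[C@@H]1C[C@@H](c3ccccc3)Oc3cc(OC)c(OC)c(OC)c31)C[C@@H](c1ccccc1)O2 | target

## Step count and risks

Total step count: 11 (step 11 is a two-stage, one-flask operation).
Longest linear sequence: 7 steps (1 → 2 → 3 → 4 → 5 → 6 → 11, or 1 → 2 → 7 → 8 → 9 → 10 → 11).

Steps most likely to fail:

Step 11 (ether coupling). Risks: TMSOTf may also ionise 8 or the product on the more electron-rich trimethoxy side, which scrambles the partners into homo-ethers. Elimination to the flav-3-ene and Friedel–Crafts attack by C8 of 8 are further risks. Fallback: replace hard Lewis-acid activation of an acetate by soft, thiophilic activation of a thio-donor in a buffered medium. Set out from 12 and exchange the 4-acetate for a thioether with thiophenol and catalytic ZnI2 (CH2Cl2, 0 °C). This gives (2S,4R)-5-acetoxy-6,7-dimethoxy-4-(phenylsulfanyl)flavan F1 (2,4-trans major; its C4 configuration is again irrelevant). Then couple F1 with the free alcohol 7 instead of 8, using AgOTf and 2,6-di-tert-butyl-4-methylpyridine over 4 Å sieves in CH2Cl2 at −40 °C. Silver removes the thiolate irreversibly, and nothing in the flask can ionise an alcohol or an ether. The fallback comes back to the route at 13, now isolated, which is deacetylated as in the second stage of step 11.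

Step 9 (resolution of the 5-acetoxy ketone). Risks: acyl migration, slow reduction next to the peri ester, or a poor selectivity factor. Fallback: run only one resolution and relay its product into this series. Set out from 5 (step 3 on larger scale) and oxidise with Dess–Martin periodinane (NaHCO3, CH2Cl2) to (S)-5,6,7-trimethoxyflavanone F2. Demethylate with BCl3 (CH2Cl2, −78 → 0 °C, no base, so C2 is not endangered) to (S)-5-hydroxy-6,7-dimethoxyflavanone F3. Reduce with NaBH4 (THF–MeOH, −10 °C, substrate-controlled axial hydride delivery) to (2S,4S)-5-hydroxy-6,7-dimethoxyflavan-4-ol F4. Acetylate both hydroxyls (Ac2O, pyridine, DMAP) to come back to the route at 12.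

Step 4 (Mitsunobu inversion). Risks: elimination to the flavene and a labile, solvolysis-prone ester 6. Fallback: replace SN2 inversion by a stereoconvergent SN1 hydrolysis. Set out from 5 and acetylate (Ac2O, pyridine, DMAP) to (2S,4S)-4-acetoxy-5,6,7-trimethoxyflavan F5. Let it solvolyse dilute and buffered (acetone–H2O 4:1, NaHCO3, 40 °C). Water enters the flavan-4-yl cation pseudo-axially and gives the 2,4-trans alcohol, so the fallback comes back to the route at 7 and bypasses steps 4 and 5. Residual cis-alcohol 5 is separated and recycled.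

## Further compounds

F1 | step 11 | (2S,4R)-5-acetoxy-6,7-dimethoxy-4-(phenylsulfanyl)flavan | c1ccccc1S[C@@H]1C[C@@H](c2ccccc2)Oc2cc(OC)c(OC)c(OC(C)=O)c21
F2 | step 9 | (S)-5,6,7-trimethoxyflavanone | O=C1C[C@@H](c2ccccc2)Oc2cc(OC)c(OC)c(OC)c21
F3 | step 9 | (S)-5-hydroxy-6,7-dimethoxyflavanone | O=C1C[C@@H](c2ccccc2)Oc2cc(OC)c(OC)c(O)c21
F4 | step 9 | (2S,4S)-5-hydroxy-6,7-dimethoxyflavan-4-ol | O[C@H]1C[C@@H](c2ccccc2)Oc2cc(OC)c(OC)c(O)c21
F5 | step 4 | (2S,4S)-4-acetoxy-5,6,7-trimethoxyflavan | CC(=O)O[C@H]1C[C@@H](c2ccccc2)Oc2cc(OC)c(OC)c(OC)c21
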